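**Plan**

- Numbering: the quinone half is ring A (benzo ring, 5-OMe) and ring B (quinone, C2-methyl, C3-aryl); the naphthol half is ring C (C1'–C4') and ring D (C5'–C8', 7'-methyl).
- Enabling feature: ring C carries oxygen on C2' and C4' with C3'–H between them, the meta-dioxygen pattern of a cyclised β-dicarbonyl. C4' can therefore be an ester carbon on ring D, and C2'/C3' an acetyl group on C1'.
- Cuts, in order: C3'–C4' (Claisen closure of ring C), then C1'–C2' (acetylation of a diarylmethane), then C3–C1' (benzylic Negishi coupling).
- Forward: rings A/B come intact from plumbagin as a bis-MOM hydroquinone bromide and ring D from 3,5-dimethylphenol. The halves are joined through C1' as a CH2 group, the acetyl group is added, and ring C closes last. C2'-O protection, C4'-O methylation, acid deprotection and air oxidation finish the route.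
- Stereochemistry: the target has no stereocentre. The sp3 centre at C1' of the Claisen precursor is racemic and disappears on aromatisation, which also creates the hindered C3–C1' axis as a racemate.

Key step: step 8

Assumption: the target is drawn without a configuration at the biaryl axis, so no control of the axis is attempted; as a substituent the hydroquinone half is the 8-methoxy-1,4-bis(methoxymethoxy)-3-methylnaphthalen-2-yl group (methoxy peri to the oxygen next to the attachment carbon).

**Route**

Step 1
Reactants: 1 plumbagin (5-hydroxy-2-methylnaphthalene-1,4-dione)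
Product: 2 5-methoxy-2-methylnaphthalene-1,4-dione
Conditions: MeI, Ag2O, CH2Cl2, rt, dark
Reagents that add atoms: iodomethane, CI
Why: Ag2O-mediated O-methylation (Williamson-type etherification under non-basic conditions) is the standard way to methylate a chelated peri hydroxyl of a naphthoquinone without base-induced decomposition of the quinone.

Step 2
Reactants: 2 5-methoxy-2-methylnaphthalene-1,4-dione
Product: 3 3-bromo-5-methoxy-2-methylnaphthalene-1,4-dione
Conditions: Br2, NaOAc, AcOH, rt
Reagents that add atoms: bromine, BrBr
Why: Addition–elimination bromination of a 2-methyl-1,4-naphthoquinone (bromine adds across the quinone double bond and acetate removes HBr) can only place bromine on C3, the single free quinone position.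

Step 3
Reactants: 3 3-bromo-5-methoxy-2-methylnaphthalene-1,4-dione
Product: 5 3-bromo-5-methoxy-1,4-bis(methoxymethoxy)-2-methylnaphthalene, via bromohydroquinone 4 (not isolated)
Conditions: Na2S2O4, EtOAc/H2O, rt; crude diol under argon, then NaH, MOMCl, DMF, 0 °C to rt
Reagents that add atoms: chloromethyl methyl ether, COCCl
Why: Dithionite reduction of the quinone followed by Williamson-type MOM ether formation on both phenoxides should turn the electrophilic quinone into a base-stable aryl bromide that tolerates organometallic steps and is unmasked by acid at the end.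

Step 4
Reactants: 6 3,5-dimethylphenol
Product: 7 1-(methoxymethoxy)-3,5-dimethylbenzene
Conditions: NaH, MOMCl, THF, 0 °C to rt
Reagents that add atoms: chloromethyl methyl ether, COCCl
Why: Williamson-type MOM ether formation installs an acid-removable group that also directs the ortho-lithiation of the next step.

Step 5
Reactants: 7 1-(methoxymethoxy)-3,5-dimethylbenzene
Product: 9 methyl 2-(methoxymethoxy)-4,6-dimethylbenzoate, via aryllithium 8 (not isolated)
Conditions: n-BuLi, TMEDA, Et2O, 0 °C to rt; then added to ClCO2Me, THF, −78 °C
Reagents that add atoms: methyl chloroformate, COC(=O)Cl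
Why: Directed ortho-metalation places lithium next to the MOM oxygen (the two ortho positions are equivalent by symmetry), and inverse addition to excess chloroformate should give the ester without over-addition.

Step 6
Reactants: 9 methyl 2-(methoxymethoxy)-4,6-dimethylbenzoate; 5 3-bromo-5-methoxy-1,4-bis(methoxymethoxy)-2-methylnaphthalene
Product: 12 methyl 2-{[8-methoxy-1,4-bis(methoxymethoxy)-3-methylnaphthalen-2-yl]methyl}-6-(methoxymethoxy)-4-methylbenzoate, via benzyllithium 10 (not isolated), via benzylzinc chloride 11 (not isolated)
Conditions: LiN(iPr)2, THF, −78 °C; ZnCl2, −78 °C to rt; then 5, Pd(OAc)2 (cat.), SPhos (cat.), THF, 50 °C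
Reagents that add atoms: none
Why: Lateral lithiation removes a proton only from the methyl group ortho to the ester, transmetalation gives an ester-tolerant benzylic zinc reagent, and Negishi sp3–sp2 coupling on zerovalent palladium with a biarylphosphine ligand suited to doubly ortho-substituted aryl bromides should join the halves at C1'.

Step 7
Reactants: 12 methyl 2-{[8-methoxy-1,4-bis(methoxymethoxy)-3-methylnaphthalen-2-yl]methyl}-6-(methoxymethoxy)-4-methylbenzoate
Product: 14 racemic methyl 2-{1-[8-methoxy-1,4-bis(methoxymethoxy)-3-methylnaphthalen-2-yl]-2-oxopropyl}-6-(methoxymethoxy)-4-methylbenzoate, via diarylmethyllithium 13 (not isolated)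
Conditions: LiN(iPr)2, THF, −78 °C; then MeC(O)N(OMe)Me, −78 to 0 °C; then AcOH, −78 °C
Reagents that add atoms: N-methoxy-N-methylacetamide, CC(=O)N(C)OC
Why: The doubly benzylic CH2, further acidified by the ortho ester, is deprotonated (lateral lithiation) and C-acylated by the N-methoxy-N-methyl amide, whose chelated tetrahedral adduct releases the ketone only on quench, so the acidic product cannot consume the carbanion; the C1' stereocentre forms racemic and is erased in step 8.

Step 8
Reactants: 14 racemic methyl 2-{1-[8-methoxy-1,4-bis(methoxymethoxy)-3-methylnaphthalen-2-yl]-2-oxopropyl}-6-(methoxymethoxy)-4-methylbenzoate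
Product: 15 4-[8-methoxy-1,4-bis(methoxymethoxy)-3-methylnaphthalen-2-yl]-8-(methoxymethoxy)-6-methylnaphthalene-1,3-diol
Conditions: LiN(iPr)2 (3 equiv), THF, −78 to 0 °C, argon; then AcOH
Reagents that add atoms: none
Why: Excess lithium amide deprotonates the ketone at the methyl carbon C3' (directly under kinetic control or through the C1',C3' dianion), this carbon attacks the neighbouring ester carbonyl C4', methoxide leaves, and the cyclic 1,3-diketone is deprotonated at once to the aromatic naphthalene-1,3-diolate, which makes the sequence irreversible. The closest known reaction is the base-mediated intramolecular Claisen (Dieckmann-type) cyclisation of methyl 2-(2-oxopropyl)benzoates to naphthalene-1,3-diols. Ring C closes in a 6-exo-trig mode. No stereocentre is formed: the racemic C1' centre becomes sp2, and the hindered biaryl axis appears as a racemate when ring C aromatises. The step needs C-acylation at C3' in preference to reaction through the more acidic C1' position, and the substrate secures it because the C1' carbanion could only close a four-membered ring, O-acylation of its enolate to an enol lactone is reversible in the presence of the liberated methoxide, and only the C3' pathway ends in an aromatic anion. Intramolecularity and the doubly ortho-substituted ester should suppress intermolecular condensation.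

Step 9
Reactants: 15 4-[8-methoxy-1,4-bis(methoxymethoxy)-3-methylnaphthalen-2-yl]-8-(methoxymethoxy)-6-methylnaphthalene-1,3-diol
Product: 16 4-[8-methoxy-1,4-bis(methoxymethoxy)-3-methylnaphthalen-2-yl]-3,8-bis(methoxymethoxy)-6-methylnaphthalen-1-ol
Conditions: MOMCl (1 equiv), iPr2NEt, CH2Cl2, 0 °C, argon
Reagents that add atoms: chloromethyl methyl ether, COCCl
Why: Site-selective MOM ether formation should occur at the C2' hydroxyl, because the C4' hydroxyl is hydrogen-bonded to the peri C5' oxygen, less acidic and flanked by the peri substituent.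

Step 10
Reactants: 16 4-[8-methoxy-1,4-bis(methoxymethoxy)-3-methylnaphthalen-2-yl]-3,8-bis(methoxymethoxy)-6-methylnaphthalen-1-ol
Product: 17 3-[4-methoxy-2,5-bis(methoxymethoxy)-7-methylnaphthalen-1-yl]-5-methoxy-1,4-bis(methoxymethoxy)-2-methylnaphthalene
Conditions: MeI, K2CO3, DMF, 40 °C
Reagents that add atoms: iodomethane, CI
Why: Williamson ether synthesis on the only remaining hydroxyl (C4'), with carbonate in a dipolar solvent to break the peri hydrogen bond, should give the methyl ether while every other oxygen is capped.

Step 11
Reactants: 17 3-[4-methoxy-2,5-bis(methoxymethoxy)-7-methylnaphthalen-1-yl]-5-methoxy-1,4-bis(methoxymethoxy)-2-methylnaphthalene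
Product: 19 3-(2,5-dihydroxy-4-methoxy-7-methylnaphthalen-1-yl)-5-methoxy-2-methylnaphthalene-1,4-dione (target), via hydroquinone 18 (not isolated)
Conditions: 3 M aq. HCl, THF, 40 °C, argon; then air, EtOAc/H2O, rt
Reagents that add atoms: none
Why: Acid-catalysed acetal hydrolysis removes all four MOM groups (water as nucleophile, not methanol, keeps the activated C2' naphthol from being etherified), and autoxidation of the electron-rich naphthalene-1,4-diol gives the quinone while rings C and D, which have no para-dioxygen pair, stay at the phenol level.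

**Compound list**

1 | plumbagin (5-hydroxy-2-methylnaphthalene-1,4-dione) | CC1=CC(=O)c2c(O)cccc2C1=O | starting material
2 | 5-methoxy-2-methylnaphthalene-1,4-dione | CC1=CC(=O)c2c(OC)cccc2C1=O | intermediate
3 | 3-bromo-5-methoxy-2-methylnaphthalene-1,4-dione | CC1=C(Br)C(=O)c2c(OC)cccc2C1=O | intermediate
4 | 3-bromo-5-methoxy-2-methylnaphthalene-1,4-diol | Cc1c(Br)c(O)c2c(OC)cccc2c1O | intermediate (not isolated)
5 | 3-bromo-5-methoxy-1,4-bis(methoxymethoxy)-2-methylnaphthalene | Cc1c(Br)c(OCOC)c2c(OC)cccc2c1OCOC | intermediate
6 | 3,5-dimethylphenol | Cc1cc(C)cc(O)c1 | starting material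
7 | 1-(methoxymethoxy)-3,5-dimethylbenzene | COCOc1cc(C)cc(C)c1 | intermediate
8 | [2-(methoxymethoxy)-4,6-dimethylphenyl]lithium | [Li]c1c(C)cc(C)cc1OCOC | intermediate (not isolated)
9 | methyl 2-(methoxymethoxy)-4,6-dimethylbenzoate | COC(=O)c1c(C)cc(C)cc1OCOC | intermediate
10 | {[2-(methoxycarbonyl)-3-(methoxymethoxy)-5-methylphenyl]methyl}lithium | [Li]Cc1cc(C)cc(OCOC)c1C(=O)OC | intermediate (not isolated)
11 | chloro{[2-(methoxycarbonyl)-3-(methoxymethoxy)-5-methylphenyl]methyl}zinc | Cl[Zn]Cc1cc(C)cc(OCOC)c1C(=O)OC | intermediate (not isolated)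
12 | methyl 2-{[8-methoxy-1,4-bis(methoxymethoxy)-3-methylnaphthalen-2-yl]methyl}-6-(methoxymethoxy)-4-methylbenzoate | COC(=O)c1c(OCOC)cc(C)cc1Cc1c(C)c(OCOC)c2cccc(OC)c2c1OCOC | intermediate
13 | {[8-methoxy-1,4-bis(methoxymethoxy)-3-methylnaphthalen-2-yl][2-(methoxycarbonyl)-3-(methoxymethoxy)-5-methylphenyl]methyl}lithium | [Li]C(c1cc(C)cc(OCOC)c1C(=O)OC)c1c(C)c(OCOC)c2cccc(OC)c2c1OCOC | intermediate (not isolated)
14 | racemic methyl 2-{1-[8-methoxy-1,4-bis(methoxymethoxy)-3-methylnaphthalen-2-yl]-2-oxopropyl}-6-(methoxymethoxy)-4-methylbenzoate | COC(=O)c1c(OCOC)cc(C)cc1C(C(C)=O)c1c(C)c(OCOC)c2cccc(OC)c2c1OCOC | intermediate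
15 | 4-[8-methoxy-1,4-bis(methoxymethoxy)-3-methylnaphthalen-2-yl]-8-(methoxymethoxy)-6-methylnaphthalene-1,3-diol (racemic axis) | Oc1cc(O)c(-c2c(C)c(OCOC)c3cccc(OC)c3c2OCOC)c2cc(C)cc(OCOC)c12 | intermediate
16 | 4-[8-methoxy-1,4-bis(methoxymethoxy)-3-methylnaphthalen-2-yl]-3,8-bis(methoxymethoxy)-6-methylnaphthalen-1-ol (racemic axis) | Oc1cc(OCOC)c(-c2c(C)c(OCOC)c3cccc(OC)c3c2OCOC)c2cc(C)cc(OCOC)c12 | intermediate
17 | 3-[4-methoxy-2,5-bis(methoxymethoxy)-7-methylnaphthalen-1-yl]-5-methoxy-1,4-bis(methoxymethoxy)-2-methylnaphthalene (racemic axis) | COc1cc(OCOC)c(-c2c(C)c(OCOC)c3cccc(OC)c3c2OCOC)c2cc(C)cc(OCOC)c12 | intermediate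
18 | 3-(2,5-dihydroxy-4-methoxy-7-methylnaphthalen-1-yl)-5-methoxy-2-methylnaphthalene-1,4-diol | COc1cc(O)c(-c2c(C)c(O)c3cccc(OC)c3c2O)c2cc(C)cc(O)c12 | intermediate (not isolated)
19 | 3-(2,5-dihydroxy-4-methoxy-7-methylnaphthalen-1-yl)-5-methoxy-2-methylnaphthalene-1,4-dione (axis configuration not specified) | COc1cccc2c1C(=O)C(c1c(O)cc(OC)c3c(O)cc(C)cc13)=C(C)C2=O | target

**Step count and risks**

Total steps: 11. Longest linear sequence: 9 steps (steps 1, 2, 3, 6, 7, 8, 9, 10, 11 from plumbagin); the ring D branch (steps 4 and 5) joins at step 6.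

Steps most likely to fail:

1. Step 7. The carbanion is shielded on both faces by the ortho substituents of the perpendicular naphthyl group, so C-acylation may be slower than proton transfer and the diarylmethane may be recovered. Fallback, from 12 back to 14: the diarylmethyllithium 13 is generated as before and added to acetaldehyde, a smaller and more electrophilic partner, at −78 °C. Cold protonation with AcOH, before the hindered alkoxide can lactonise onto the ester, should give the hydroxy ester F1 as a diastereomer mixture. Dess–Martin periodinane with NaHCO3 in CH2Cl2 then oxidises the carbinol to ketone 14.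

2. Step 8. O-acylation of the C1' enolate (enol-lactone formation) or retro-Claisen loss of the acetyl group may outrun C–C closure onto the hindered ester. Fallback, from 14 back to 15: the methyl carbon C3' is first methoxycarbonylated (NaH, dimethyl carbonate, THF, reflux; acylation at the hindered C1' is reversible and unproductive) to the β-keto ester F2. Its doubly activated C3'–H is now the most acidic site, so no C1' enolate is needed. NaOMe in MeOH should then close the same C3'–C4' bond by Dieckmann condensation to the methyl naphthoate F3. KOH in aqueous ethanol at reflux followed by mild acidification gives the naphthoic acid F4, which decarboxylates on gentle warming to diol 15.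

3. Step 6. Oxidative addition into the electron-rich, doubly ortho-substituted bromide may be slow, leaving the benzylic zinc reagent to homocouple or be protonated. Fallback, from 9 and 2 back to 12: the benzyllithium 10 is quenched with CO2 to the arylacetic acid F5. Silver-catalysed persulfate decarboxylation (Kochi–Anderson radical alkylation; AgNO3 cat., (NH4)2S2O8, MeCN/H2O, 65 °C) in the presence of quinone 2 should add the benzylic radical to the only free quinone position, C3, to give the benzylquinone F6. A ring D acetal that suffers in this acidic medium would be restored in the MOM protection that follows. Na2S2O4 reduction gives the benzylhydroquinone F7, and NaH/MOMCl in DMF gives diarylmethane 12. This detour bypasses the bromination of step 2 for the material routed through it.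

**Further compounds**

F1 | step 7 | methyl 2-{2-hydroxy-1-[8-methoxy-1,4-bis(methoxymethoxy)-3-methylnaphthalen-2-yl]propyl}-6-(methoxymethoxy)-4-methylbenzoate (racemic mixture of diastereomers) | COC(=O)c1c(OCOC)cc(C)cc1C(C(C)O)c1c(C)c(OCOC)c2cccc(OC)c2c1OCOC
F2 | step 8 | racemic methyl 4-[8-methoxy-1,4-bis(methoxymethoxy)-3-methylnaphthalen-2-yl]-4-[2-(methoxycarbonyl)-3-(methoxymethoxy)-5-methylphenyl]-3-oxobutanoate | COC(=O)CC(=O)C(c1cc(C)cc(OCOC)c1C(=O)OC)c1c(C)c(OCOC)c2cccc(OC)c2c1OCOC
F3 | step 8 | methyl 1,3-dihydroxy-4-[8-methoxy-1,4-bis(methoxymethoxy)-3-methylnaphthalen-2-yl]-8-(methoxymethoxy)-6-methylnaphthalene-2-carboxylate | COC(=O)c1c(O)c(-c2c(C)c(OCOC)c3cccc(OC)c3c2OCOC)c2cc(C)cc(OCOC)c2c1O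
F4 | step 8 | 1,3-dihydroxy-4-[8-methoxy-1,4-bis(methoxymethoxy)-3-methylnaphthalen-2-yl]-8-(methoxymethoxy)-6-methylnaphthalene-2-carboxylic acid | OC(=O)c1c(O)c(-c2c(C)c(OCOC)c3cccc(OC)c3c2OCOC)c2cc(C)cc(OCOC)c2c1O
F5 | step 6 | [2-(methoxycarbonyl)-3-(methoxymethoxy)-5-methylphenyl]acetic acid | COC(=O)c1c(OCOC)cc(C)cc1CC(=O)O
F6 | step 6 | methyl 2-[(8-methoxy-3-methyl-1,4-dioxo-1,4-dihydronaphthalen-2-yl)methyl]-6-(methoxymethoxy)-4-methylbenzoate | COC(=O)c1c(OCOC)cc(C)cc1CC1=C(C)C(=O)c2cccc(OC)c2C1=O
F7 | step 6 | methyl 2-[(1,4-dihydroxy-8-methoxy-3-methylnaphthalen-2-yl)methyl]-6-(methoxymethoxy)-4-methylbenzoate | COC(=O)c1c(OCOC)cc(C)cc1Cc1c(C)c(O)c2cccc(OC)c2c1O
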